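**Remarks on the chemistry**

- Locants follow kaurane numbering: ring A is C1–C5 and C10; C18 is the methyl on C4, C19 the lactone carbonyl carbon, C20 the methyl on C10; C6–C7 is the tether; C8, C9 and C11–C16 form the bicyclooctane; C17 is the methylene carbon.
- A geranyl unit supplies only C1–C6, C10 and C18–C20. C7 is therefore added at the start as a vinyl group, whose outer carbon is later removed by ozonolysis. Commercial (E)-geranyl bromide is the C10 source.
- The two ring carbonyls of 19 are diastereotopic, not enantiotopic, because ring A is already chiral. Step 13 is a catalyst-controlled choice between diastereotopic groups.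
- C13–H2 of 19 is an ordinary ketone α-methylene, since the doubly activated position C8 is quaternary. Enolisation relies on the palladium-bound carbonyl, not on special acidity. The 1,3-diketone can undergo retro-Claisen cleavage, so an anhydrous, non-nucleophilic base is used.
- No structural error was found: 20 maps onto 24 by C14=O → CH2. Only CIP labels change: C13 is S in 20 and R in 24; C8 is S in 20 and 24 but R in 21.
- Compound 7 is written as the exocyclic alkene. Any C1=C10 isomer formed with it is carried along, because step 9 should convert both into 12.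
- The ligand antipode written in step 13 is provisional; the antipode that leads to 20 must be identified by running both.

## Structural features

The target is a 9,10-seco-kaurane acetate built from two bridged bicycles joined by the C6–C7 tether. One is a 6-oxabicyclo[3.2.1]octan-7-one (ring A with the C19→C10 γ-lactone bridge). The other is a bicyclo[3.2.1]octane carrying the C9 ketone and the exocyclic C16=C17 alkene. Ring A holds four contiguous stereocentres: C3 (acetoxy), C4 (quaternary), C5 (tether) and C10 (quaternary); in the lactone the acetoxy group and the C6 branch are both axial and syn, so C5 sits next to an easily ionised C10 in a strained ring. The other half has the quaternary bridgehead C8 and the bridgehead C13, which depend on each other through the bridge but are separated from C5 by two methylene groups. Fragile groups are the acetate, the tertiary-alkyl lactone, the acid-sensitive 1,1-disubstituted alkene and, in intermediates, a 1,3-diketone open to retro-Claisen cleavage. The real difficulty is absolute control of C8 and C13, which ring A cannot influence. The key step uses the fact that C8 is quaternary, flanked by the C9 carbonyl and by C14, which is one bond from C13. A second carbonyl at C14 turns the ring C8–C9–C11–C12–C13–C14 into a 2,2-disubstituted cyclohexane-1,3-dione with prochiral C8, so a palladium-mediated C13–C16 bond from a 2-bromoallyl arm sets both bridgeheads at once.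

## Logic of the disconnections

**24 ⇒ 21 ⇒ 20.** No skeletal bond is cut; the C14 methylene is traced back to a carbonyl through the tosylhydrazone. The extra oxygen is what makes C13 nucleophilic and C8 prochiral one stage earlier. The forward sequence must tell the strained, non-enolisable C14 ketone from the C9 ketone and must spare the alkene, lactone and acetate.

**20 ⇒ 19.** The C13–C16 bond is cut, opening the five-membered ring of the bicyclooctane. This removes both bridgehead stereocentres and one ring and leaves a dione half with no stereocentre. The forward step needs a catalyst that chooses one of two carbonyl arms and joins an sp2 carbon to an enolate carbon in a bridged closure.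

**19 ⇒ 17 + 18.** The C8–C15 bond is cut at the carbon between two carbonyls, the natural site for alkylation by an allylic halide. This returns a monosubstituted dione and a commercial C3 unit. The forward step must alkylate on carbon, not oxygen; no stereochemistry is at stake because C8 stays prochiral.

**17 ⇒ 14 + 15.** The C7–C8 bond is cut as a reductive alkylation. This separates the chiral half from the commercial ring. The forward step must stop at mono-alkylation and be neutral enough for lactone and acetate.

**14 ⇒ 12.** The C7 aldehyde is traced to a terminal alkene with one extra carbon. An alkene passes untouched through the earlier oxidations and the cationic cyclisation, where an oxygen function at C7 could capture the C10 cation. The demand is that no other alkene remains when it is cleaved, so the lactone must be closed first.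

**12 ⇒ 11.** The C10–O bond of the lactone is cut. The bridged ring A becomes a simple cyclohexane with an exocyclic alkene and a carboxylic acid, and C10 ceases to be a stereocentre. The forward step must add the acid in the Markovnikov sense to the 1,1-disubstituted alkene only, without disturbing C5.

**11 ⇒ 9 ⇒ 8 ⇒ 7 (through 10).** These are functional-group changes: the acid from a silyl-protected primary alcohol, the acetate from the free C3 hydroxyl. The order must prevent acetyl migration to O19, and the oxidation must spare two alkenes.

**7 ⇒ 6.** The C4–C5 bond is cut, opening ring A to an acyclic epoxy triene. Three contiguous stereocentres are reduced to one epoxide and one alkene geometry. The forward step demands a chair transition state, anti opening at C4 and proton loss away from C5.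

**6 ⇒ 5 ⇒ 4.** The silyl group and the epoxide oxygen are removed, leaving an (E)-allylic alcohol. The forward epoxidation must be reagent-controlled and confined to the allylic alkene.

**4 ⇒ 3.** The C19 oxygen is removed. The forward allylic oxidation must pick the E-methyl of the terminal alkene among three alkenes.

**3 ⇒ 1 + 2.** The C6–C7 bond is cut between an allylic bromide and a vinyl nucleophile, both commercial. The coupling must occur at the primary allylic carbon with retention of the E geometry.

## Other disconnections considered

**Alternative 1:** The cut is C4–C5, made as the last ring on a substrate that already carries the bicyclooctanone. The epoxy diene A2 would be treated with MeAlCl2: the epoxide opens at C4, C5 attacks through a chair, and the C10 cation loses a proton to give A1. Acetylation, oxidation of C19 and lactonisation would follow.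
- In favour: one Sharpless epoxide fixes C3, C4 and C5. This is the same reaction as step 5 of the chosen plan, so on ring A stereocontrol the two plans are equal.
- Better in one respect: the palladium step would run on a dione without ring A, where the two carbonyls are truly enantiotopic and selectivity is easier to measure and optimise.
- Against: A2 carries the C9 ketone, which binds the Lewis acid, and the C16=C17 alkene, which is as prone to protonation as the alkene meant to react.
- Against, more seriously: closing the lactone at C10 after A1 needs exactly the reactivity (protonation or halonium formation at a 1,1-disubstituted alkene) that C16=C17 shares. That alkene would have to be masked as a ketone and restored later.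
- C8 cannot be alkylated once it is a bridgehead, so A2 would still be made through the same dione alkylations and palladium closure.
- Comparison: the bonds are the same in a different order; the cationic step is less protected; step economy is at best equal and probably two or three steps worse.

**Alternative 2:** The cuts are C8–C15 and C9–C16, the latter re-opened afterwards. Sensitised irradiation of the 1,5-diene A4 (C8=C9 silyl enol ether plus an acrylate on C13) should give the crossed adduct A3, a bicyclo[2.1.1]hexane. Fluoride would then trigger a Grob-type retro-aldol opening of C9–C16 to the keto ester A5.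
- In favour: C8 is created under substrate control from C13 through a rigid cage, with no chiral catalyst; on predictability of the C8/C13 relationship it is at least equal.
- Better: the photoreaction is neutral, and no surplus oxygen is left at C14, so the deoxygenation and its site-selectivity question disappear.
- Against: C13 must be set beforehand and is as remote from ring A as C8, so an independent asymmetric step is still needed.
- Against: A4 has an α-substituted acrylate next to that stereocentre, which invites double-bond migration.
- Against: in A5, C16 carries an ester instead of the methylene. Its carbon must be reduced in the presence of a ketone, a lactone and an acetate and then dehydrated toward C16, which costs at least three further steps.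
- Comparison: structurally elegant and mechanistically robust at the key step, but longer overall and no simpler stereochemically.

**Alternative 3:** The cut is C12–C13. In the cyclopentanone A7 the enamine or enolate at C13 would add to C12 of the acryloyl group on C8, closing the six-membered ring to give A6. Methylenation of the less hindered C16 ketone would finish the skeleton.
- In favour: Michael closures to bicyclo[3.2.1]octanediones are well established and need no transition metal. On reliability of the bond-forming event it is better.
- Better: A6 has the right oxygen pattern, so no deoxygenation is needed.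
- Against: C8 must already be a defined quaternary stereocentre in A7, far from ring A, with no short asymmetric solution in sight.
- Against: the vinyl ketone is prone to polymerisation, enolisation toward C15 competes unproductively, and the C16 ketone must be methylenated selectively over C9.
- Comparison: the chosen plan creates C8 and C13 in the ring-forming step from a precursor two steps from the aldehyde. Alternative 3 moves the stereochemical burden to an earlier and harder problem and is expected to be longer.

Key step: step 13

## Route

Step 1
Reactants: 1 geranyl bromide; 2 vinylmagnesium bromide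
Product: 3 (4E)-5,9-dimethyldeca-1,4,8-triene
Conditions: CuI (5 mol %), THF, −30 °C to 0 °C
Reagents that add atoms: none
Why: Copper-catalysed cross-coupling of an allylic bromide with an alkenyl Grignard reagent; attack should occur at the primary carbon because the other allylic terminus is fully substituted, with the E geometry of C5=C10 retained. This installs C7 together with one sacrificial carbon.

Step 2
Reactants: 3 (4E)-5,9-dimethyldeca-1,4,8-triene
Product: 4 (2E,6E)-2,6-dimethyldeca-2,6,9-trien-1-ol
Conditions: SeO2 (10 mol %), t-BuOOH (3 equiv), salicylic acid (10 mol %), CH2Cl2, 0 °C to rt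
Reagents that add atoms: tert-butyl hydroperoxide, CC(C)(C)OO (stoichiometric oxygen source); selenium dioxide, O=[Se]=O (oxygen carrier)
Why: Selenium dioxide allylic oxidation (ene reaction, then [2,3]-sigmatropic shift); the terminal trisubstituted alkene is the most accessible and is oxidised at the methyl trans to the chain. This should give the (E)-allylic alcohol at C19 and leave the vinyl group and, largely, the internal alkene.

Step 3
Reactants: 4 (2E,6E)-2,6-dimethyldeca-2,6,9-trien-1-ol
Product: 5 [(2S,3S)-2-methyl-3-[(3E)-3-methylhepta-3,6-dien-1-yl]oxiran-2-yl]methanol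
Conditions: Ti(OiPr)4 (10 mol %), L-(+)-diethyl tartrate (12 mol %), t-BuOOH (2 equiv), 4 Å molecular sieves, CH2Cl2, −20 °C
Reagents that add atoms: tert-butyl hydroperoxide, CC(C)(C)OO
Why: Sharpless asymmetric epoxidation; the titanium tartrate complex epoxidises only the allylic alcohol, and the L-(+)-tartrate delivers oxygen to the face that gives the (2S,3S)-epoxide. This fixes C3 (S) and the configuration of C4 before its inversion.

Step 4
Reactants: 5 [(2S,3S)-2-methyl-3-[(3E)-3-methylhepta-3,6-dien-1-yl]oxiran-2-yl]methanol
Product: 6 tert-butyl{[(2S,3S)-2-methyl-3-[(3E)-3-methylhepta-3,6-dien-1-yl]oxiran-2-yl]methoxy}diphenylsilane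
Conditions: TBDPSCl, imidazole, DMF, rt
Reagents that add atoms: tert-butyl(chloro)diphenylsilane, CC(C)(C)[Si](Cl)(c1ccccc1)c1ccccc1
Why: Standard silylation of the primary alcohol; the bulky, weakly coordinating silyl ether should survive the Lewis acid of step 5 and prevents alkoxide-directed opening of the epoxide at C3.

Step 5
Reactants: 6 tert-butyl{[(2S,3S)-2-methyl-3-[(3E)-3-methylhepta-3,6-dien-1-yl]oxiran-2-yl]methoxy}diphenylsilane
Product: 7 (1S,2R,3R)-2-{[tert-butyl(diphenyl)silyl]oxymethyl}-2-methyl-4-methylidene-3-(prop-2-en-1-yl)cyclohexan-1-ol
Conditions: MeAlCl2 (1.5 equiv), CH2Cl2, −78 °C; aq. NaHCO3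
Reagents that add atoms: none
Why: Lewis-acid-initiated epoxide–olefin (cation–olefin) cyclisation: the C5=C10 alkene opens the activated epoxide at tertiary C4 with inversion through a chair transition state (6-endo), so O3, C19 and C6 all end up equatorial; C3 keeps its configuration, C4 and C5 follow from the epoxide and alkene geometry, and the C10 cation loses a C20 proton. The unactivated vinyl group should not take part.

Step 6
Reactants: 7 (1S,2R,3R)-2-{[tert-butyl(diphenyl)silyl]oxymethyl}-2-methyl-4-methylidene-3-(prop-2-en-1-yl)cyclohexan-1-ol
Product: 8 (1S,2R,3R)-2-{[tert-butyl(diphenyl)silyl]oxymethyl}-2-methyl-4-methylidene-3-(prop-2-en-1-yl)cyclohexyl acetate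
Conditions: Ac2O, pyridine, DMAP (cat.), CH2Cl2, rt
Reagents that add atoms: acetic anhydride, CC(=O)OC(C)=O
Why: DMAP-catalysed acetylation of the secondary alcohol; it installs the C3 acetate of the target and protects O3 during oxidation and lactonisation.

Step 7
Reactants: 8 (1S,2R,3R)-2-{[tert-butyl(diphenyl)silyl]oxymethyl}-2-methyl-4-methylidene-3-(prop-2-en-1-yl)cyclohexyl acetate
Product: 9 (1S,2R,3R)-2-(hydroxymethyl)-2-methyl-4-methylidene-3-(prop-2-en-1-yl)cyclohexyl acetate
Conditions: HF·pyridine, THF/pyridine, 0 °C to rt
Reagents that add atoms: none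
Why: Fluoride-induced desilylation under mildly acidic conditions, chosen because basic fluoride could move the acetyl group from O3 to the neighbouring primary oxygen; alkenes and acetate are inert.

Step 8
Reactants: 9 (1S,2R,3R)-2-(hydroxymethyl)-2-methyl-4-methylidene-3-(prop-2-en-1-yl)cyclohexyl acetate
Product: 11 (1S,2R,6S)-6-acetoxy-1-methyl-3-methylidene-2-(prop-2-en-1-yl)cyclohexane-1-carboxylic acid, via the aldehyde 10 (not isolated)
Conditions: TEMPO (10 mol %), PhI(OAc)2 (1.2 equiv), CH2Cl2, rt; then NaClO2, NaH2PO4, 2-methylbut-2-ene, t-BuOH/H2O, 0 °C to rt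
Reagents that add atoms: sodium chlorite, [Na+].[O-]Cl=O
Why: Oxoammonium (TEMPO) oxidation of the neopentyl primary alcohol to an aldehyde that has no α-hydrogen and cannot epimerise, followed by Pinnick oxidation to the acid; 2-methylbut-2-ene scavenges hypochlorite so the two alkenes are spared.

Step 9
Reactants: 11 (1S,2R,6S)-6-acetoxy-1-methyl-3-methylidene-2-(prop-2-en-1-yl)cyclohexane-1-carboxylic acid
Product: 12 (1S,2S,5S,8S)-1,5-dimethyl-7-oxo-8-(prop-2-en-1-yl)-6-oxabicyclo[3.2.1]octan-2-yl acetate
Conditions: p-TsOH·H2O (10 mol %), CH2Cl2, 0 °C to rt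
Reagents that add atoms: none
Why: Brønsted-acid-catalysed Markovnikov hydroacyloxylation: carboxyl-assisted protonation of the 1,1-disubstituted alkene at C20 and 5-exo capture of tertiary C10 by the C19 carboxyl close the γ-lactone. The bridge can form only with oxygen on the face of C10 cis to C19, which sets C10 (S); the monosubstituted allyl alkene should not be protonated. A weak acid at low temperature is used so that the C10 cation is captured before it can lose H5.

Step 10
Reactants: 12 (1S,2S,5S,8S)-1,5-dimethyl-7-oxo-8-(prop-2-en-1-yl)-6-oxabicyclo[3.2.1]octan-2-yl acetate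
Product: 14 (1S,2S,5S,8S)-1,5-dimethyl-7-oxo-8-(2-oxoethyl)-6-oxabicyclo[3.2.1]octan-2-yl acetate, via the ozonide 13 (not isolated)
Conditions: O3, CH2Cl2, −78 °C; then Me2S, −78 °C to rt
Reagents that add atoms: ozone, [O-][O+]=O
Why: Ozonolysis of the only remaining alkene with reductive work-up; the sacrificial carbon leaves as formaldehyde and the C7 aldehyde remains, with lactone and acetate inert to ozone.

Step 11
Reactants: 14 (1S,2S,5S,8S)-1,5-dimethyl-7-oxo-8-(2-oxoethyl)-6-oxabicyclo[3.2.1]octan-2-yl acetate; 15 cyclohexane-1,3-dione
Product: 17 (1S,2S,5S,8S)-8-[2-(2,6-dioxocyclohexyl)ethyl]-1,5-dimethyl-7-oxo-6-oxabicyclo[3.2.1]octan-2-yl acetate, via the alkylidene dione 16 (not isolated)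
Conditions: Hantzsch ester (1.1 equiv), L-proline (10 mol %), CH2Cl2, rt
Reagents that add atoms: none
Why: Organocatalytic three-component reductive alkylation: proline-catalysed Knoevenagel condensation gives the alkylidene dione, which is reduced at once by hydride transfer from the Hantzsch ester so that a second dione cannot add. This forms C7–C8 under neutral conditions.

Step 12
Reactants: 17 (1S,2S,5S,8S)-8-[2-(2,6-dioxocyclohexyl)ethyl]-1,5-dimethyl-7-oxo-6-oxabicyclo[3.2.1]octan-2-yl acetate; 18 2,3-dibromopropene
Product: 19 (1S,2S,5S,8S)-8-{2-[1-(2-bromoprop-2-en-1-yl)-2,6-dioxocyclohexyl]ethyl}-1,5-dimethyl-7-oxo-6-oxabicyclo[3.2.1]octan-2-yl acetate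
Conditions: K2CO3, acetone, 50 °C
Reagents that add atoms: none
Why: C-alkylation of the 2-alkyl-1,3-dione enolate by SN2 displacement of the allylic bromide (the vinylic bromide does not react) creates the quaternary, still prochiral C8; carbonate in acetone is mild enough for acetate and lactone.

Step 13
Reactants: 19 (1S,2S,5S,8S)-8-{2-[1-(2-bromoprop-2-en-1-yl)-2,6-dioxocyclohexyl]ethyl}-1,5-dimethyl-7-oxo-6-oxabicyclo[3.2.1]octan-2-yl acetate
Product: 20 (1S,2S,5S,8S)-1,5-dimethyl-8-{2-[(1S,5S)-6-methylidene-2,8-dioxobicyclo[3.2.1]octan-1-yl]ethyl}-7-oxo-6-oxabicyclo[3.2.1]octan-2-yl acetate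
Conditions: Pd2(dba)3 (5 mol %), (R)-DTBM-SEGPHOS (12 mol %), K3PO4 (3 equiv), toluene, 80 °C
Reagents that add atoms: none
Why: Proposed new method: zerovalent palladium inserts into the C16–Br bond of 19 to give an alkenylpalladium bromide (divalent palladium) held over the dione by the C15 methylene; phosphate-assisted enolisation of one of the two flanking carbonyl arms gives a C-bound palladium enolate at C13 (a six-membered C,C-palladacycle), and reductive elimination forms C13–C16 and returns zerovalent palladium. The closest known reaction types are the palladium-catalysed intramolecular α-alkenylation of ketones with vinyl halides and the enantioselective desymmetrising α-arylation of 2,2-disubstituted cyclic 1,3-diketones, which have not been combined on a 2-bromoallyl dione with ligand-controlled choice of the carbonyl arm. The one ring that closes is the cyclopentane C8–C15–C16–C13–C14, formed in a 5-exo sense with respect to the alkenyl carbon (C17 stays exocyclic) and enolendo with respect to the enolate, which turns the cyclohexanedione into the bicyclo[3.2.1]octane. C8 becomes stereogenic through the choice between the C9 and the C14 arm, made by the chiral pocket of the bisphosphine on palladium; the ring A stereocentres are too remote to help or hinder. C13 is not chosen independently, because the two-carbon bridge can span C8 and C13 on one side only, so its configuration follows from that of C8. Regiochemistry needs no control, since C8 is quaternary and only C13 or its mirror carbon C11 can reach C16, and a second alkenylation is excluded once C13 is a bridgehead. C–C over C–O reductive elimination is expected because the alternative product would be a strained bicyclic dienol ether, and the anhydrous, non-nucleophilic base is chosen so that the acetate, the lactone and the retro-Claisen-prone 1,3-diketone are not attacked.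

Step 14
Reactants: 20 (1S,2S,5S,8S)-1,5-dimethyl-8-{2-[(1S,5S)-6-methylidene-2,8-dioxobicyclo[3.2.1]octan-1-yl]ethyl}-7-oxo-6-oxabicyclo[3.2.1]octan-2-yl acetate
Product: 21 (1S,2S,5S,8S)-1,5-dimethyl-8-{2-[(1R,5S)-6-methylidene-8-[2-(4-methylbenzenesulfonyl)hydrazinylidene]-2-oxobicyclo[3.2.1]octan-1-yl]ethyl}-7-oxo-6-oxabicyclo[3.2.1]octan-2-yl acetate
Conditions: TsNHNH2 (1.05 equiv), PPTS (5 mol %), THF/EtOH, rt to 40 °C
Reagents that add atoms: 4-methylbenzenesulfonohydrazide, Cc1ccc(cc1)S(=O)(=O)NN
Why: Condensation of the sulfonyl hydrazide with the more electrophilic ketone: the C14 carbonyl sits on the one-carbon bridge, is angle-strained and has only the small bridgehead hydrogen in its plane, whereas the C9 carbonyl is an ordinary cyclohexanone flanked by quaternary C8. One equivalent of reagent should therefore give the C14 mono-hydrazone.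

Step 15
Reactants: 21 (1S,2S,5S,8S)-1,5-dimethyl-8-{2-[(1R,5S)-6-methylidene-8-[2-(4-methylbenzenesulfonyl)hydrazinylidene]-2-oxobicyclo[3.2.1]octan-1-yl]ethyl}-7-oxo-6-oxabicyclo[3.2.1]octan-2-yl acetate
Product: 24 (1S,2S,5S,8S)-1,5-dimethyl-8-{2-[(1S,5R)-6-methylidene-2-oxobicyclo[3.2.1]octan-1-yl]ethyl}-7-oxo-6-oxabicyclo[3.2.1]octan-2-yl acetate (the target), via the boryl tosylhydrazine 22 (not isolated), via the diazene 23 (not isolated)
Conditions: catecholborane (1.5 equiv), CHCl3, 0 °C; then NaOAc·3H2O, 60 °C
Reagents that add atoms: none
Why: Tosylhydrazone reduction, a mild variant of the Wolff–Kishner deoxygenation: catecholborane adds hydride to C14, acetate then expels sulfinate to give the diazene, which loses N2 and leaves the C14 methylene. Esters, the lactone and the alkene should not react with catecholborane at this temperature, and the hindered C9 ketone reacts more slowly than the C=N bond.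

## Compound list

1 | geranyl bromide, (2E)-1-bromo-3,7-dimethylocta-2,6-diene | CC(C)=CCC/C(C)=C/CBr | starting material
2 | vinylmagnesium bromide | C=C[Mg]Br | starting material
3 | (4E)-5,9-dimethyldeca-1,4,8-triene | C=CC/C=C(\C)CCC=C(C)C | intermediate
4 | (2E,6E)-2,6-dimethyldeca-2,6,9-trien-1-ol | OC/C(C)=C/CC/C(C)=C/CC=C | intermediate
5 | [(2S,3S)-2-methyl-3-[(3E)-3-methylhepta-3,6-dien-1-yl]oxiran-2-yl]methanol | C=CC/C=C(\C)CC[C@@H]1O[C@@]1(C)CO | intermediate
6 | tert-butyl{[(2S,3S)-2-methyl-3-[(3E)-3-methylhepta-3,6-dien-1-yl]oxiran-2-yl]methoxy}diphenylsilane | C=CC/C=C(\C)CC[C@@H]1O[C@@]1(C)CO[Si](c2ccccc2)(c2ccccc2)C(C)(C)C | intermediate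
7 | (1S,2R,3R)-2-{[tert-butyl(diphenyl)silyl]oxymethyl}-2-methyl-4-methylidene-3-(prop-2-en-1-yl)cyclohexan-1-ol | C=CC[C@@H]1C(=C)CC[C@H](O)[C@@]1(C)CO[Si](c2ccccc2)(c2ccccc2)C(C)(C)C | intermediate
8 | (1S,2R,3R)-2-{[tert-butyl(diphenyl)silyl]oxymethyl}-2-methyl-4-methylidene-3-(prop-2-en-1-yl)cyclohexyl acetate | C=CC[C@@H]1C(=C)CC[C@H](OC(C)=O)[C@@]1(C)CO[Si](c2ccccc2)(c2ccccc2)C(C)(C)C | intermediate
9 | (1S,2R,3R)-2-(hydroxymethyl)-2-methyl-4-methylidene-3-(prop-2-en-1-yl)cyclohexyl acetate | C=CC[C@@H]1C(=C)CC[C@H](OC(C)=O)[C@@]1(C)CO | intermediate
10 | (1S,2S,3R)-2-formyl-2-methyl-4-methylidene-3-(prop-2-en-1-yl)cyclohexyl acetate (formed in the flask) | C=CC[C@@H]1C(=C)CC[C@H](OC(C)=O)[C@@]1(C)C=O | intermediate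
11 | (1S,2R,6S)-6-acetoxy-1-methyl-3-methylidene-2-(prop-2-en-1-yl)cyclohexane-1-carboxylic acid | C=CC[C@@H]1C(=C)CC[C@H](OC(C)=O)[C@@]1(C)C(=O)O | intermediate
12 | (1S,2S,5S,8S)-1,5-dimethyl-7-oxo-8-(prop-2-en-1-yl)-6-oxabicyclo[3.2.1]octan-2-yl acetate | C=CC[C@H]1[C@]2(C)C(=O)O[C@@]1(C)CC[C@@H]2OC(C)=O | intermediate
13 | (1S,2S,5S,8S)-1,5-dimethyl-7-oxo-8-(1,2,4-trioxolan-3-ylmethyl)-6-oxabicyclo[3.2.1]octan-2-yl acetate, the ozonide of 12 (trioxolane carbon undefined; formed in the flask) | C1(OOCO1)C[C@H]2[C@]3(C)C(=O)O[C@@]2(C)CC[C@@H]3OC(C)=O | intermediate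
14 | (1S,2S,5S,8S)-1,5-dimethyl-7-oxo-8-(2-oxoethyl)-6-oxabicyclo[3.2.1]octan-2-yl acetate | O=CC[C@H]1[C@]2(C)C(=O)O[C@@]1(C)CC[C@@H]2OC(C)=O | intermediate
15 | cyclohexane-1,3-dione | O=C1CCCC(=O)C1 | starting material
16 | (1S,2S,5S,8S)-8-[2-(2,6-dioxocyclohexylidene)ethyl]-1,5-dimethyl-7-oxo-6-oxabicyclo[3.2.1]octan-2-yl acetate (formed in the flask) | O=C1CCCC(=O)C1=CC[C@H]2[C@]3(C)C(=O)O[C@@]2(C)CC[C@@H]3OC(C)=O | intermediate
17 | (1S,2S,5S,8S)-8-[2-(2,6-dioxocyclohexyl)ethyl]-1,5-dimethyl-7-oxo-6-oxabicyclo[3.2.1]octan-2-yl acetate (drawn as the diketo tautomer) | O=C1CCCC(=O)C1CC[C@H]2[C@]3(C)C(=O)O[C@@]2(C)CC[C@@H]3OC(C)=O | intermediate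
18 | 2,3-dibromopropene | C=C(Br)CBr | starting material
19 | (1S,2S,5S,8S)-8-{2-[1-(2-bromoprop-2-en-1-yl)-2,6-dioxocyclohexyl]ethyl}-1,5-dimethyl-7-oxo-6-oxabicyclo[3.2.1]octan-2-yl acetate | C=C(Br)CC1(CC[C@H]2[C@]3(C)C(=O)O[C@@]2(C)CC[C@@H]3OC(C)=O)C(=O)CCCC1=O | intermediate
20 | (1S,2S,5S,8S)-1,5-dimethyl-8-{2-[(1S,5S)-6-methylidene-2,8-dioxobicyclo[3.2.1]octan-1-yl]ethyl}-7-oxo-6-oxabicyclo[3.2.1]octan-2-yl acetate | C=C1C[C@]2(CC[C@H]3[C@]4(C)C(=O)O[C@@]3(C)CC[C@@H]4OC(C)=O)C(=O)[C@H]1CCC2=O | intermediate
21 | (1S,2S,5S,8S)-1,5-dimethyl-8-{2-[(1R,5S)-6-methylidene-8-[2-(4-methylbenzenesulfonyl)hydrazinylidene]-2-oxobicyclo[3.2.1]octan-1-yl]ethyl}-7-oxo-6-oxabicyclo[3.2.1]octan-2-yl acetate (C=N geometry undefined) | C=C1C[C@]2(CC[C@H]3[C@]4(C)C(=O)O[C@@]3(C)CC[C@@H]4OC(C)=O)C(=NNS(=O)(=O)c5ccc(C)cc5)[C@H]1CCC2=O | intermediate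
22 | hydride adduct of 21 at C14 carrying a 1,3,2-benzodioxaborol-2-yl group on the nitrogen bound to C14 (C14 undefined; formed in the flask) | C=C1C[C@]2(CC[C@H]3[C@]4(C)C(=O)O[C@@]3(C)CC[C@@H]4OC(C)=O)C(N(NS(=O)(=O)c5ccc(C)cc5)B5Oc6ccccc6O5)[C@H]1CCC2=O | intermediate
23 | C14 diazene, the compound 24 bearing N=NH on C14 (C14 undefined; formed in the flask) | C=C1C[C@]2(CC[C@H]3[C@]4(C)C(=O)O[C@@]3(C)CC[C@@H]4OC(C)=O)C(N=N)[C@H]1CCC2=O | intermediate
24 | (1S,2S,5S,8S)-1,5-dimethyl-8-{2-[(1S,5R)-6-methylidene-2-oxobicyclo[3.2.1]octan-1-yl]ethyl}-7-oxo-6-oxabicyclo[3.2.1]octan-2-yl acetate, CNP0204681.1 | C=C1C[C@]2(CC[C@H]3[C@]4(C)C(=O)O[C@@]3(C)CC[C@@H]4OC(C)=O)C[C@H]1CCC2=O | target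

## Step count and least certain steps

Total step count: 15. Longest linear sequence: 15 steps, from 1 to 24; compounds 2, 15 and 18 are commercial.

**Step 13 (key step, proposed new method).** The most likely failure is weak discrimination between the two carbonyl arms, giving low selectivity at C8/C13, because no precedent places a bisphosphine-bound alkenylpalladium over a dione of this shape. Slow enolisation with the weak base could also lead to loss of bromine without ring closure. The fallback uses known chemistry and gives up catalyst control.
- It sets out from 17. C-alkylation with propargyl bromide (K2CO3, acetone) gives the 2-propargyl dione F1.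
- TBSOTf and Et3N convert one carbonyl into the mono(silyl enol ether) F2, formed as both C8 epimers.
- Ph3PAuCl/AgSbF6 (monovalent gold, 5 mol %) in CH2Cl2/MeOH effects a 5-exo-dig Conia-ene-type closure of the silyl enol ether onto the alkyne, forming the same C13–C16 bond.
- This gives 20 together with its (8R,13R) diastereomer F3, which is a diastereomer because ring A is enantiopure and is removed by chromatography. The route is rejoined at 20.

**Step 14.** The likely failure is incomplete site discrimination in hydrazone formation (reaction at C9 or at both ketones), because the preference rests only on strain and local hindrance. The fallback replaces innate selectivity by protection.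
- It sets out from 20. TBSOTf and Et3N (CH2Cl2, −78 to 0 °C) silylate the only enolisable ketone, C9, giving the C9 silyl enol ether F4; C14 cannot enolise, since C8 is quaternary and C13 a bridgehead.
- TsNHNH2 without acid (THF, MgSO4) can then give only the C14 tosylhydrazone F5.
- Catecholborane followed by NaOAc·3H2O gives the silyl enol ether of the target F6.
- HF·pyridine frees the C9 ketone, rejoining the route at 24.

**Step 9.** The likely failure is erosion of configuration at C5 by reversible proton loss from the C10 cation toward C5 and re-protonation from either face; the C5-epimeric lactone is the less strained one. Closure may also be slow because it needs the ring-flipped conformer. The fallback avoids a free cation.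
- It sets out from 11. I2 and NaHCO3 in MeCN at 0 °C effect a kinetic anti iodolactonisation to the iodolactone F7. The 5-exo closure at the 1,1-disubstituted alkene is expected to outrun 6-exo closure at the allyl group.
- Bu3SnH, AIBN and catalytic PhSeSePh in benzene at 80 °C remove iodine. The selenol formed in the flask donates hydrogen fast enough to intercept the C20 radical before it adds to the allyl group.
- The route is rejoined at 12.

**Step 5.** The likely failure is diversion of the cationic pathway: hydride shift in the opened epoxide to a C3 ketone, chloride capture, or loss of H5 instead of a C20 proton, which would erase C5. The fallback changes from cationic to radical ring closure.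
- It sets out from 6. Cp2TiCl (trivalent titanium, made from Cp2TiCl2 and Mn dust, THF, rt) opens the epoxide homolytically at C4.
- The tertiary radical adds 6-endo to C5=C10, and the C10 radical is trapped by a second Cp2TiCl and undergoes β-hydride elimination to the exocyclic alkene.
- The route is rejoined directly at 7, so this fallback makes no compound outside the list (F0).
- The cost: C4 is then set by the equatorial preference of the silyloxymethyl group rather than by inversion, so a C4 epimer may have to be separated.

**Step 12.** The likely failure is O-alkylation of the dione enolate competing with C-alkylation. The fallback makes the O-alkyl compound on purpose.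
- It sets out from 17. Treatment with 18 and Cs2CO3 in DMF at 0 °C gives the 2-bromoallyl enol ether F8.
- Heating in toluene at 150 °C in a sealed tube induces a Claisen rearrangement that moves the bromoallyl group to C8.
- The route is rejoined at 19.

## Further compounds

F1 | step 13 | 2-propargyl analogue of 19: (1S,2S,5S,8S)-8-{2-[2,6-dioxo-1-(prop-2-yn-1-yl)cyclohexyl]ethyl}-1,5-dimethyl-7-oxo-6-oxabicyclo[3.2.1]octan-2-yl acetate | C#CCC1(CC[C@H]2[C@]3(C)C(=O)O[C@@]2(C)CC[C@@H]3OC(C)=O)C(=O)CCCC1=O
F2 | step 13 | mono(tert-butyldimethylsilyl enol ether) of F1, both C8 epimers | C#CCC1(CC[C@H]2[C@]3(C)C(=O)O[C@@]2(C)CC[C@@H]3OC(C)=O)C(=O)CCC=C1O[Si](C)(C)C(C)(C)C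
F3 | step 13 | (8R,13R) diastereomer of 20 (bicyclooctanedione part 1R,5R) | C=C1C[C@@]2(CC[C@H]3[C@]4(C)C(=O)O[C@@]3(C)CC[C@@H]4OC(C)=O)C(=O)[C@@H]1CCC2=O
F4 | step 14 | C9 tert-butyldimethylsilyl enol ether of 20 (C9=C11) | C=C1C[C@]2(CC[C@H]3[C@]4(C)C(=O)O[C@@]3(C)CC[C@@H]4OC(C)=O)C(=O)[C@H]1CC=C2O[Si](C)(C)C(C)(C)C
F5 | step 14 | C14 tosylhydrazone of F4 | C=C1C[C@]2(CC[C@H]3[C@]4(C)C(=O)O[C@@]3(C)CC[C@@H]4OC(C)=O)C(=NNS(=O)(=O)c5ccc(C)cc5)[C@H]1CC=C2O[Si](C)(C)C(C)(C)C
F6 | step 14 | C9 tert-butyldimethylsilyl enol ether of 24 | C=C1C[C@]2(CC[C@H]3[C@]4(C)C(=O)O[C@@]3(C)CC[C@@H]4OC(C)=O)C[C@H]1CC=C2O[Si](C)(C)C(C)(C)C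
F7 | step 9 | iodolactone: 12 with CH2I in place of the C20 methyl, configuration as in 12 | C=CC[C@H]1[C@]2(C)C(=O)O[C@@]1(CI)CC[C@@H]2OC(C)=O
F0 | step 5 | none | none
F8 | step 12 | 3-(2-bromoprop-2-en-1-yloxy)cyclohex-2-enone isomer of 19 (O-alkylated enol ether) | C=C(Br)COC1=C(CC[C@H]2[C@]3(C)C(=O)O[C@@]2(C)CC[C@@H]3OC(C)=O)C(=O)CCC1
A1 | alternative 1 | ring A cyclohexanol with exocyclic C10 methylene on the finished bicyclooctanone | C=C1C[C@]2(CC[C@@H]3C(=C)CC[C@H](O)[C@@]3(C)CO[Si](c4ccccc4)(c4ccccc4)C(C)(C)C)C[C@H]1CCC2=O
A2 | alternative 1 | (3S,4S)-epoxy (5E)-diene silyl ether attached at C8 of the bicyclooctanone | C=C1C[C@]2(CC/C=C(\C)CC[C@@H]3O[C@@]3(C)CO[Si](c4ccccc4)(c4ccccc4)C(C)(C)C)C[C@H]1CCC2=O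
A3 | alternative 2 | tricyclic cyclobutane photoadduct (bicyclo[2.1.1]hexane) | O=C(OCc1ccccc1)[C@]12C[C@]3(CC[C@H]4[C@]5(C)C(=O)O[C@@]4(C)CC[C@@H]5OC(C)=O)C[C@H]1CC[C@]23O[Si](C)(C)C(C)(C)C
A4 | alternative 2 | benzyl 2-(cyclohexenyl)acrylate with the C8=C9 silyl enol ether | C=C(C(=O)OCc1ccccc1)[C@@H]1CCC(O[Si](C)(C)C(C)(C)C)=C(CC[C@H]2[C@]3(C)C(=O)O[C@@]2(C)CC[C@@H]3OC(C)=O)C1
A5 | alternative 2 | bicyclo[3.2.1]octan-2-one with a benzyl ester on C16 (C16 undefined) | O=C(OCc1ccccc1)C1C[C@]2(CC[C@H]3[C@]4(C)C(=O)O[C@@]3(C)CC[C@@H]4OC(C)=O)C[C@H]1CCC2=O
A6 | alternative 3 | bicyclo[3.2.1]octane-2,6-dione with the lactone attached | O=C1C[C@]2(CC[C@H]3[C@]4(C)C(=O)O[C@@]3(C)CC[C@@H]4OC(C)=O)C[C@H]1CCC2=O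
A7 | alternative 3 | 3-acryloyl-3-(lactone-ethyl)cyclopentanone | C=CC(=O)[C@@]1(CC[C@H]2[C@]3(C)C(=O)O[C@@]2(C)CC[C@@H]3OC(C)=O)CCC(=O)C1
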